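**Plan**
- Retrosynthesis: the 4'-O–Si bond and the C4–OH bond (back to C4–OMe) are cut first, then C8–prenyl (via C8–Br), and last ring C at C3–C4, O1–C2 and C4–OMe, which leaves 2,6-dihydroxy-4-methoxybenzaldehyde, trimethyl orthoformate and a 4-silyloxystyrene.
- Enabling feature: in ring C the C3 methylene lies between C2 (bonded to O1 and the B-ring aryl) and C4 (oxygen-bearing and benzylic to the 5,7-dioxygenated ring A). O1–C8a–C4a–C4(OR) can therefore be read as a 4-alkoxy o-quinone methide and C2–C3 as a styrene, and the two ortho hydroxyls of the aldehyde are equivalent.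
- Forward order: rings A and B are bought, ring C is made in one three-component step, then C8 is brominated and prenylated, C4–OMe is exchanged for C4–OH and the silyl group is removed.
- Stereochemistry: C2 (S) comes from the chiral counter-anion of the Brønsted acid in the cycloaddition; C4 (R) is set at the end by axial capture of water by the C4 cation, trans to the equatorial C2 aryl group.

Key step: step 3

Assumption 1: the sense of induction of the chiral acid cannot be predicted, so the catalyst enantiomer that delivers the (2S) adduct is taken, and its mirror image is used if the sense proves opposite.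
Assumption 2: compounds 9–11 are drawn as the 2,4-trans (4R) epimers; any (2S,4S) epimer formed alongside is carried through the same steps, because C4 is re-ionised in step 6.

**Step 1**
Reactants: 1 2,4,6-trihydroxybenzaldehyde
Product: 2 2,6-dihydroxy-4-methoxybenzaldehyde
Conditions: MeI (1.05 equiv), Li2CO3 (1.1 equiv), DMF, rt to 40 °C
Reagents that add atoms: iodomethane, CI
Why: Williamson etherification under weak-base control: the 4-hydroxyl, para to the formyl group and outside its hydrogen-bonded chelate, is the most acidic and most accessible phenol, so one equivalent of iodomethane should alkylate it alone and leave the two ortho hydroxyls equivalent.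

**Step 2**
Reactants: 3 4-acetoxystyrene
Product: 5 4-(triisopropylsilyloxy)styrene, via 4-vinylphenol 4 (not isolated)
Conditions: K2CO3 (10 mol %), MeOH, BHT (trace), 0 °C; solvent removed below 25 °C; then TIPSCl (1.2 equiv), imidazole (2.5 equiv), DMF, 0 °C to rt
Reagents that add atoms: chlorotriisopropylsilane, CC(C)[Si](Cl)(C(C)C)C(C)C
Why: Base-catalysed transesterification of the aryl acetate followed by silylation of the phenol (silyl chloride/imidazole); the polymerisation-prone vinylphenol is kept cold, inhibited and silylated at once, and the triisopropylsilyl ether is chosen because it should outlast the Brønsted acid of step 3, the aqueous base of step 5 and the dilute acid of step 6.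

**Step 3**
Reactants: 2 2,6-dihydroxy-4-methoxybenzaldehyde; 5 4-(triisopropylsilyloxy)styrene; 6 trimethyl orthoformate
Product: 9 (2S,4R)-4,7-dimethoxy-2-[4-(triisopropylsilyloxy)phenyl]chroman-5-ol, via dimethyl acetal 7 (not isolated), via methoxy-o-quinone methide 8 (not isolated)
Conditions: 2 (1.0 equiv), 6 (1.5 equiv), 5 (2.0 equiv), confined chiral BINOL-derived imidodiphosphoric acid (5 mol %), CH2Cl2, −40 to −10 °C; Et3N quench
Reagents that add atoms: none
Why: Proposed new method: the acid should turn 2 and 6 into acetal 7 and ionise it to the O-methyl oxocarbenium ion, the protonated form of quinone methide 8, which the 5- and 7-oxygens stabilise and which stays paired with the chiral imidodiphosphate through its two phenolic O–H bonds; the CH2 terminus of styrene 5 attacks the cationic carbon (C3–C4) and the phenolic oxygen then captures the developing 4-silyloxybenzyl cation (O1–C2), an asynchronous inverse-demand hetero-[4+2] that leaves the methoxy group on C4. The nearest established reactions are the Lewis-acid-promoted, racemic condensation of a salicylaldehyde, an orthoformate and a styrene to 2-aryl-4-alkoxychromans, and the intramolecular variant in which a confined chiral phosphoric-type acid steers an alkoxy-o-quinone methide onto a tethered olefin. Ring C closes as the six-membered ring of the cycloaddition, its last bond being O1–C2, formed when the phenol oxygen captures the benzylic cation in a chair-like arrangement with the aryl group pseudo-equatorial. C2 (S) is fixed by the confined chiral counter-anion, which leaves one face of the hydrogen-bonded ion pair and one orientation of the styrene aryl group open; C4 is fixed in the same event and is expected pseudo-axial (R, trans), away from the peri 5-hydroxyl. The step needs three selectivities: regiochemistry, secured by the polarity of the partners and by the mirror symmetry of 2 that makes both hydroxyls the same; ionisation of the acetal in preference to the product ether, secured by the extra oxygen on the oxocarbenium carbon; and face selectivity at C2, which rests on the catalyst alone.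

**Step 4**
Reactants: 9 (2S,4R)-4,7-dimethoxy-2-[4-(triisopropylsilyloxy)phenyl]chroman-5-ol
Product: 10 (2S,4R)-8-bromo-4,7-dimethoxy-2-[4-(triisopropylsilyloxy)phenyl]chroman-5-ol
Conditions: NBS (1.0 equiv), NaHCO3 (solid), CH2Cl2, −78 to −40 °C, dark
Reagents that add atoms: N-bromosuccinimide, O=C1CCC(=O)N1Br
Why: Electrophilic aromatic bromination of a phenol: C8 is para to the free 5-hydroxyl, ortho to both the 7-methoxyl and O1, and less crowded than C6, it is the position at which 5,7-dioxygenated flavans normally react with NBS, ring B is far less activated, and brominating before the prenyl olefin is present avoids attack on that double bond.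

**Step 5**
Reactants: 10 (2S,4R)-8-bromo-4,7-dimethoxy-2-[4-(triisopropylsilyloxy)phenyl]chroman-5-ol
Product: 11 (2S,4R)-4,7-dimethoxy-8-(3-methylbut-2-en-1-yl)-2-[4-(triisopropylsilyloxy)phenyl]chroman-5-ol
Conditions: prenyl-B(pin) (1.5 equiv), Pd-PEPPSI-IPent (3 mol %), K3PO4 (3 equiv), THF/H2O (10:1), 50 °C, degassed
Reagents that add atoms: 3-methylbut-2-enylboronic acid pinacol ester, CC(C)=CCB1OC(C)(C)C(C)(C)O1
Why: Suzuki–Miyaura coupling of an allylboronate: with the very bulky N-heterocyclic carbene ligand the prenyl-palladium intermediate should undergo reductive elimination at its unhindered CH2 terminus, giving the linear 3-methylbut-2-enyl group at C8, and the free phenol and the aryl triisopropylsilyl ether tolerate aqueous phosphate.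

**Step 6**
Reactants: 11 (2S,4R)-4,7-dimethoxy-8-(3-methylbut-2-en-1-yl)-2-[4-(triisopropylsilyloxy)phenyl]chroman-5-ol
Product: 12 (2S,4R)-7-methoxy-8-(3-methylbut-2-en-1-yl)-2-[4-(triisopropylsilyloxy)phenyl]chromane-4,5-diol
Conditions: p-TsOH·H2O (5 mol %), acetone/H2O (3:1), 0.005 M, 0 °C; NaHCO3 quench
Reagents that add atoms: water, O
Why: SN1 solvolysis of a 4-alkoxyflavan: the ortho 5-hydroxyl and para 7-methoxyl allow C4–OMe to ionise in very dilute acid to the benzylic cation (protonated o-quinone methide), which water, present in large excess, should capture along the axial trajectory of the half-chair to place the hydroxyl trans to the equatorial C2 aryl group (4R), while O1–C2, the silyl ether and the prenyl olefin need stronger acid to react and high dilution suppresses attack by C6 of a second molecule.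

**Step 7**
Reactants: 12 (2S,4R)-7-methoxy-8-(3-methylbut-2-en-1-yl)-2-[4-(triisopropylsilyloxy)phenyl]chromane-4,5-diol
Product: 13 (2S,4R)-2-(4-hydroxyphenyl)-7-methoxy-8-(3-methylbut-2-en-1-yl)chromane-4,5-diol (4,5,4'-trihydroxy-7-methoxy-8-prenylflavan)
Conditions: TBAF (1.1 equiv), AcOH (1.1 equiv), THF, 0 °C; pH 7 buffer work-up
Reagents that add atoms: none
Why: Fluoride-induced cleavage of the aryl silyl ether (Si–O to Si–F), buffered with acetic acid so that the sensitive 5-hydroxyflavan-4-ol meets neither a free phenoxide nor a strong acid; no stereocenter is involved.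

**Compound list**
1 | 2,4,6-trihydroxybenzaldehyde | O=Cc1c(O)cc(O)cc1O | starting material
2 | 2,6-dihydroxy-4-methoxybenzaldehyde | COc1cc(O)c(C=O)c(O)c1 | intermediate
3 | 4-acetoxystyrene | CC(=O)Oc1ccc(C=C)cc1 | starting material
4 | 4-vinylphenol | C=Cc1ccc(O)cc1 | intermediate
5 | 4-(triisopropylsilyloxy)styrene | C=Cc1ccc(O[Si](C(C)C)(C(C)C)C(C)C)cc1 | intermediate
6 | trimethyl orthoformate | COC(OC)OC | starting material
7 | 2-(dimethoxymethyl)-5-methoxybenzene-1,3-diol (dimethyl acetal of 2) | COc1cc(O)c(C(OC)OC)c(O)c1 | intermediate
8 | 5-hydroxy-3-methoxy-6-(methoxymethylidene)cyclohexa-2,4-dien-1-one (methoxy-o-quinone methide, neutral form; reacts O-protonated) | COC=C1C(=O)C=C(OC)C=C1O | intermediate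
9 | (2S,4R)-4,7-dimethoxy-2-[4-(triisopropylsilyloxy)phenyl]chroman-5-ol (2,4-trans) | COc1cc(O)c2c(c1)O[C@H](c1ccc(O[Si](C(C)C)(C(C)C)C(C)C)cc1)C[C@H]2OC | intermediate
10 | (2S,4R)-8-bromo-4,7-dimethoxy-2-[4-(triisopropylsilyloxy)phenyl]chroman-5-ol | COc1cc(O)c2c(c1Br)O[C@H](c1ccc(O[Si](C(C)C)(C(C)C)C(C)C)cc1)C[C@H]2OC | intermediate
11 | (2S,4R)-4,7-dimethoxy-8-(3-methylbut-2-en-1-yl)-2-[4-(triisopropylsilyloxy)phenyl]chroman-5-ol | COc1cc(O)c2c(c1CC=C(C)C)O[C@H](c1ccc(O[Si](C(C)C)(C(C)C)C(C)C)cc1)C[C@H]2OC | intermediate
12 | (2S,4R)-7-methoxy-8-(3-methylbut-2-en-1-yl)-2-[4-(triisopropylsilyloxy)phenyl]chromane-4,5-diol | COc1cc(O)c2c(c1CC=C(C)C)O[C@H](c1ccc(O[Si](C(C)C)(C(C)C)C(C)C)cc1)C[C@H]2O | intermediate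
13 | (2S,4R)-2-(4-hydroxyphenyl)-7-methoxy-8-(3-methylbut-2-en-1-yl)chromane-4,5-diol (2,4-trans) | COc1cc(O)c2c(c1CC=C(C)C)O[C@H](c1ccc(O)cc1)C[C@H]2O | target

**Step count**
Total: 7 steps. Longest linear sequence: 6 steps (1, 3, 4, 5, 6, 7); step 2 is the side branch to the styrene.

**Steps most likely to fail**

Step 3 (proposed new method). The styrene is not held by the catalyst, so face discrimination at C2 may be poor. The cation may also be consumed by Friedel–Crafts attack of the electron-rich ring A of the product, or the acid may oligomerise the styrene. The fallback uses known chemistry and sets out from 2 together with 5 and 6. The three components are combined under an achiral Lewis acid (Sc(OTf)3 cat., CH2Cl2, 0 °C to rt), which should give the trans adduct as a racemate, that is 9 together with its mirror image (2R,4S)-4,7-dimethoxy-2-[4-(triisopropylsilyloxy)phenyl]chroman-5-ol F1. The two are separated by preparative chromatography on a chiral stationary phase, and the route is rejoined at 9.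

Step 6. Capture of the C4 cation by water may lose its trans preference if the product re-ionises. The cation may also be taken by C6 of a second molecule (oligomerisation) or lose a C3 proton to a flav-3-ene. The fallback sets out from 11 and replaces equilibrating protic solvolysis by a two-stage exchange. Thiolysis with excess benzyl mercaptan (AcOH cat., CH2Cl2, 0 °C) lets a soft nucleophile outrun oligomerisation and should give the stable, purifiable (2S,4R)-4-(benzylsulfanyl)-7-methoxy-8-(3-methylbut-2-en-1-yl)-2-[4-(triisopropylsilyloxy)phenyl]chroman-5-ol F2. The thioether is then activated by a thiophilic silver salt (AgBF4, 2,6-di-tert-butylpyridine, THF/H2O, −40 to 0 °C), so that water adds once, under kinetic control and without protic acid, and the route is rejoined at 12.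

Step 5. Oxidative addition may be sluggish at a bromide flanked by two alkoxy groups and para to a phenoxide. Coupling may occur at the tertiary allyl terminus, the bromide may be lost by protodehalogenation, or base may expel methoxide from C4. The fallback sets out from 9 and needs neither step 4 nor palladium. O-Alkylation of the 5-hydroxyl (prenyl bromide, K2CO3, acetone, rt) should give (2S,4R)-4,7-dimethoxy-5-(3-methylbut-2-en-1-yloxy)-2-[4-(triisopropylsilyloxy)phenyl]chromane F3. A Eu(fod)3-catalysed Claisen–Cope (para-Claisen) rearrangement (CHCl3, 60 °C) then moves the allyl unit through C6 to C8 and returns the 5-hydroxyl, rejoining the route at 11.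

**Further compounds**
F1 | step 3 | (2R,4S)-4,7-dimethoxy-2-[4-(triisopropylsilyloxy)phenyl]chroman-5-ol | COc1cc(O)c2c(c1)O[C@@H](c1ccc(O[Si](C(C)C)(C(C)C)C(C)C)cc1)C[C@@H]2OC
F2 | step 6 | (2S,4R)-4-(benzylsulfanyl)-7-methoxy-8-(3-methylbut-2-en-1-yl)-2-[4-(triisopropylsilyloxy)phenyl]chroman-5-ol | COc1cc(O)c2c(c1CC=C(C)C)O[C@H](c1ccc(O[Si](C(C)C)(C(C)C)C(C)C)cc1)C[C@H]2SCc1ccccc1
F3 | step 5 | (2S,4R)-4,7-dimethoxy-5-(3-methylbut-2-en-1-yloxy)-2-[4-(triisopropylsilyloxy)phenyl]chromane | COc1cc(OCC=C(C)C)c2c(c1)O[C@H](c1ccc(O[Si](C(C)C)(C(C)C)C(C)C)cc1)C[C@H]2OC
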